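Ar denotes the aryl group of phenol 10 throughout: 2-{4-[2,4-dimethoxy-6-(2,4,6-trimethoxyphenoxy)phenoxy]-2,6-dimethoxyphenoxy}-4,6-dimethoxyphenyl.

## Analysis of the target

The target (C30H22O15) is a linear pentamer of phloroglucinol: five benzene rings, A to E, joined only by four diaryl ether oxygens, with no carbon–carbon bond between rings. It has no stereocentre, and rotation about the ether bonds is free, so nothing stereochemical has to be set. Ring A is a 3,5-dihydroxyphenoxy group. Rings B and D carry ether oxygens at C1 and C6 and hydroxyls at C2 and C4; ring C carries ether oxygens at C1 and C4 and hydroxyls at C2 and C6; ring E is a 2,4,6-trihydroxyphenoxy end group. The eleven free phenolic hydroxyls make the compound very electron-rich, polar and prone to air oxidation, so they must stay masked until the last step, and the unmasking must spare the four diaryl ethers. The hard part is the ether bonds: the oxygens on ring B C1, ring C C1 and ring D C1 are each flanked by two oxygen substituents, and no ring carries an acceptor that would help an arylation. The strategy rests on ring A being attached through one atom only, the oxygen on ring B C1 that sits between the C2 hydroxyl and the C6 aryloxy group, and on its three oxygens being mutually meta. That is the pattern a vinylketene–ynol ether benzannulation delivers, so ring A can be grown on this crowded oxygen instead of being coupled to it.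

## Retrosynthetic reasoning

**26 from 25.** All eleven hydroxyls are unmasked together by Lewis-acid dealkylation of 25, which carries nine methyl ethers, one ethyl ether and one free phenol. Methyl ethers are chosen because they survive base, copper, peracid, alkyllithium and heat, and because their cleavage leaves diaryl ethers intact.

**25 from 16 and 20.** Two carbon–carbon bonds of ring A are cut: the bond between the hydroxyl-bearing carbon and the CH that lies between hydroxyl and aryloxy, and the bond between the hydroxyl-bearing carbon and the CH next to the ethoxy carbon. This leaves a two-carbon piece that already holds the ring B oxygen (ynol ether 16) and a four-carbon piece (cyclobutenone 20). The cut is made here because it removes the need to arylate the most encumbered phenol of the sequence with an unactivated 3,5-dioxygenated aryl halide. The forward reaction has to form both bonds with one regiochemistry, so that aryloxy, hydroxyl and ethoxy end up 1,3,5.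

**16 from 10 and 11.** The O–C(sp) bond is cut. The ethynyl group is put on the phenol oxygen of 10 as a dichlorovinyl group (13) by addition to the small, linear chloroalkyne 12 released from 11. Two equivalents of an alkyllithium then convert 13 into the acetylide 15, which is protonated. A linear two-carbon electrophile reaches an oxygen that an aryl electrophile approaches only with difficulty.

**20 from 17 and 18.** The four-membered ring is cut into ketene 19 and ethoxyacetylene 17. Ketene is obtained by gas-phase pyrolysis of acetone 18, and its cycloaddition to 17 gives 20 in one step.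

**10 from 8.** The phenol oxygen on ring B C1 is traced back to a formyl group. The aldehyde 8 is oxidised by a peracid to formate 9, which is cleaved. The aldehyde serves twice: as the activating group for the ether formation that introduced ring B, and as a masked phenol during the copper coupling.

**8 from 5 and 7.** The ring C C4–O bond is cut. This is the only ether bond whose carbon partner has no ortho substituent, so a copper-catalysed coupling of the hindered phenol 5 with the open bromide of 7 is reasonable there. The cut divides the tetramer into two dimers of similar size.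

**5 from 1 and 2; 7 from 6 and 2.** The ring D C6–O and ring B C6–O bonds are both made by the same substitution on fluoro aldehyde 2. The hindered but electron-rich phenoxides of 1 and 6 are the nucleophiles. The electrophilic carbon of 2 has the activating formyl group as its only ortho neighbour. Oxidation of 3 through 4 gives 5; the bromine of 6 is carried through untouched as the handle for the coupling.

## Alternatives that were turned down

**Alternative 1:** ring C is brought in as a dichloro dimethoxy arene bound to a cyclopentadienylruthenium cation (complex A2), and both of its ether bonds are cut. In the forward direction A2 would undergo two SNAr displacements in one flask, and irradiation would then release the permethylated pentamer A1. The phenoxide of 5 reacts first at the open chloride (ring C C4), and the phenoxide of the A–B phenol A3 second at the chloride between the two methoxy groups (ring C C1).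
- For: the plan is the most convergent of all (two rings, one ring, two rings), metal activation turns an electron-rich ring into a good SNAr substrate under mild conditions, and A1 is one dealkylation from the target.
- Against: the ruthenium is stoichiometric. The second displacement happens on a complex that has just gained a donor substituent, at a carbon flanked by two methoxy groups, with an ortho-substituted phenoxide, and it is placed last on the most valuable material. A3 still contains the ring A–O–ring B C1 bond, so that hindered arylation is only moved upstream.
- Comparison: alternative 1 is stronger on convergence and on length of the longest linear sequence. The chosen route offers instead that every electrophilic carbon has at most one ortho substituent, that no precious metal is consumed, and that the most hindered ether oxygen never has to be arylated.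

**Alternative 2:** ring D is built from a four-membered ring by cutting its C3–C4 bond. Heating the 4-hydroxy-4-(1-methoxyvinyl)cyclobutenone A5, which carries ring E as an aryloxy group, would open it to a dienylketene; six-electron closure and tautomerisation would give the D–E hydroquinone A4.
- For: the cascade is intramolecular and mild, the substitution pattern follows from connectivity alone, and the two hydroxyls of A4 are sterically distinct, so methylation of the open one would lead to 5.
- Against: the key step is spent on the easiest part of the molecule. It delivers a two-ring piece that the chosen route reaches in two steps from 1 and 2. A5 itself needs several steps, including a carbonyl addition of an alkenyllithium that competes with conjugate addition and expulsion of the aryloxide. Three ether bonds remain unsolved.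
- Comparison: as an electrocyclic cascade it is probably more reliable than the chosen key step, because no bimolecular cycloaddition is required. The chosen route uses the same logic at ring A, on the assembled tetramer, where it replaces the hardest arylation.

**Alternative 3:** ring C is made from an acyclic six-carbon keto enoate A7 that already carries the A–B and D–E aryloxy groups, by cutting the ring C C1–C6 bond. Excess LiN(SiMe3)2 would doubly deprotonate A7, the aryloxy-bearing carbanion would attack the ester, and aromatisation would give A6, the pentamer with free ring C C2 and C6 hydroxyls.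
- For: both ether oxygens of ring C are attached before the ring exists, by alkylation and conjugate addition, so no arylation at ring C is needed; the plan is convergent; A6 needs no protection on ring C.
- Against: A7 requires A3 (again the ring A–O–ring B bond), 5 and a differentiated six-carbon chain, which makes the route longer. The dianion can lose aryloxide by elimination from the vinylogous carbonate, and only the (E) enoate can close. The product is a very electron-rich resorcinol formed in strong base.
- Comparison: the convergence on paper is better. The chosen route keeps four rings aromatic from purchase and confines its risk to one ring made from two small reagents, whereas here the riskiest event consumes both dimers.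

Key step: step 9

## Route

Remark on the chemistry: 13 is drawn as the (E) isomer expected from anti addition to 12; its geometry is irrelevant because both chlorines are lost in step 7. Compound 22 has one transient stereocentre, forms as a racemate and loses the centre within the same step.

Step 1
Reactants: 1 2,4,6-trimethoxyphenol; 2 2-fluoro-4,6-dimethoxybenzaldehyde
Product: 3 2,4-dimethoxy-6-(2,4,6-trimethoxyphenoxy)benzaldehyde (D–E aldehyde)
Conditions: Cs2CO3, DMSO (degassed), 110 °C, Ar
Reagents that add atoms: none
Why: Nucleophilic aromatic substitution (SNAr): the ortho formyl group stabilises the Meisenheimer adduct and both methoxy groups of 2 are meta to fluorine, so they do not oppose attack; the phenoxide of 1 has no free ortho or para carbon, so only O-arylation is possible.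

Step 2
Reactants: 3 D–E aldehyde
Product: 5 2,4-dimethoxy-6-(2,4,6-trimethoxyphenoxy)phenol (D–E phenol), via aryl formate 4 (not isolated)
Conditions: mCPBA (1.2 equiv), CH2Cl2, 0 °C to rt; then K2CO3 (cat.), MeOH, rt, Ar
Reagents that add atoms: mCPBA (3-chloroperoxybenzoic acid), OOC(=O)c1cccc(Cl)c1
Why: Baeyer–Villiger oxidation in its Dakin form: the trioxygenated aryl group migrates in preference to hydrogen to give the formate, which methanolysis cleaves; a small excess of peracid at low temperature limits oxidation of the electron-rich rings.

Step 3
Reactants: 6 4-bromo-2,6-dimethoxyphenol; 2 2-fluoro-4,6-dimethoxybenzaldehyde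
Product: 7 2-(4-bromo-2,6-dimethoxyphenoxy)-4,6-dimethoxybenzaldehyde (B–C bromo aldehyde)
Conditions: Cs2CO3, DMSO (degassed), 110 °C, Ar
Reagents that add atoms: none
Why: The same SNAr as in step 1; without a metal catalyst the aryl bromide of 6 is inert and is kept as the handle for step 4.

Step 4
Reactants: 5 D–E phenol; 7 B–C bromo aldehyde
Product: 8 2-{4-[2,4-dimethoxy-6-(2,4,6-trimethoxyphenoxy)phenoxy]-2,6-dimethoxyphenoxy}-4,6-dimethoxybenzaldehyde (tetramer aldehyde)
Conditions: CuI (10 mol%), picolinic acid (20 mol%), K3PO4, DMSO, 100 °C, Ar
Reagents that add atoms: none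
Why: Ullmann-type copper-catalysed diaryl ether synthesis: the bromide of 7 has no ortho substituent, so the hindrance lies only on the phenol, which picolinate-ligated copper tolerates; the non-enolisable aldehyde is inert and remains as the masked ring B phenol.

Step 5
Reactants: 8 tetramer aldehyde
Product: 10 B–C–D–E tetramer phenol ArOH, via tetramer formate 9 (not isolated)
Conditions: mCPBA (1.2 equiv), CH2Cl2, 0 °C to rt; then K2CO3 (cat.), MeOH, rt, Ar
Reagents that add atoms: mCPBA (3-chloroperoxybenzoic acid), OOC(=O)c1cccc(Cl)c1
Why: Dakin-type Baeyer–Villiger oxidation as in step 2; ring B is 2,4,6-trioxygenated and migrates readily, and the oxygen is placed exactly on ring B C1.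

Step 6
Reactants: 10 tetramer phenol ArOH; 11 trichloroethylene
Product: 13 (E)-1,2-dichlorovinyl ether ArO–C(Cl)=CHCl, via dichloroacetylene 12 (not isolated)
Conditions: K2CO3, DMF, 70 °C
Reagents that add atoms: none
Why: Base dehydrochlorinates 11 to the chloroalkyne, to which the phenoxide adds in anti fashion, a known route from phenols to aryl dichlorovinyl ethers; the small linear electrophile reaches the oxygen between the methoxy and aryloxy groups easily.

Step 7
Reactants: 13 dichlorovinyl ether
Product: 16 aryl ethynyl ether ArO–C≡CH, via chloroethynyl ether 14 (not isolated), via lithium acetylide 15 (not isolated)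
Conditions: n-BuLi (2.3 equiv), THF, −78 to −40 °C; then MeOH, −78 °C; cold aqueous work-up, solution used at once
Reagents that add atoms: none
Why: Deprotonation and β-elimination of LiCl give the chloroalkyne, chlorine–lithium exchange gives the acetylide, and protonation gives the terminal ynol ether (the established dichlorovinyl ether route to ynol ethers); at −78 °C elimination outruns ring lithiation.

Step 8
Reactants: 17 ethoxyacetylene; 18 acetone
Product: 20 3-ethoxycyclobut-2-en-1-one, via ketene 19 (not isolated)
Conditions: 18 pyrolysed over a glowing filament (ketene lamp, ca. 700 °C), unchanged 18 condensed out; gas stream passed into 17, CH2Cl2, −20 to 0 °C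
Reagents that add atoms: none
Why: Thermal cracking of acetone gives one molecule of ketene and one of methane, which leaves with the gas stream; ketene then undergoes the classical [2+2] cycloaddition with the ynol ether, in which the nucleophilic terminal alkyne carbon bonds to the ketene carbonyl carbon and so fixes the 3-ethoxy pattern.

Step 9
Reactants: 16 aryl ethynyl ether ArO–C≡CH; 20 3-ethoxycyclobut-2-en-1-one
Product: 25 3-ethoxy-5-(aryloxy)phenol ArO–C6H3(OEt)(OH) (pentamer monophenol), via ethoxyvinylketene 21 (not isolated), via alkenylcyclobutenone 22 (not isolated), via dienylketene 23 (not isolated), via cyclohexadienone 24 (not isolated)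
Conditions: 20 (2.5 equiv, in portions), toluene, sealed tube, 80 °C then 110 °C, Ar; then K2CO3 (cat.), MeOH, rt
Reagents that add atoms: none
Why: On heating, 20 undergoes four-electron electrocyclic opening to the vinylketene 21. The unsubstituted, nucleophilic alkyne carbon of 16 attacks the ketene carbonyl carbon and the oxygen-bearing alkyne carbon bonds to the ketene α-carbon, a regioselective [2+2] cycloaddition that forms the first C–C bond and gives 22. Cyclobutenone 22 opens reversibly to dienylketene 23; only the isomer with the ethoxyvinyl group turned towards the ketene reacts on, and reversibility funnels material through it. Ring A then closes by thermal disrotatory six-electron electrocyclisation between the ketene carbon and the terminal methylene (second C–C bond), and dienone 24 tautomerises irreversibly to phenol 25. The closest known reaction is the Danheiser benzannulation of cyclobutenones with alkoxy- and silyloxyalkynes to resorcinol derivatives; an aryloxyalkyne and a 3-alkoxycyclobutenone are less usual members of the two partner classes. The only selectivity needed is the orientation of the [2+2]; the polarisation of the ynol ether secures it and places aryloxy, hydroxyl and ethoxy mutually meta, and no stereocentre remains. An aryl ynol ether has no β-hydrogen for retro-ene loss of an alkene, so it should tolerate the temperature needed to open 20; portionwise addition keeps the ketene concentration low, and the final methanolysis returns any product O-acylated by excess ketene.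

Step 10
Reactants: 25 pentamer monophenol
Product: 26 target pentamer
Conditions: BBr3 (ca. 20 equiv), CH2Cl2, −78 °C to rt; MeOH then H2O; degassed solvents, reversed-phase purification
Reagents that add atoms: none
Why: Lewis-acid ether cleavage: bromide attacks the methyl and ethyl carbons of the boron-complexed ethers (SN2), which diaryl ethers cannot undergo, so the nine methyl ethers and the ethyl ether fall while the four ring-to-ring oxygens stay.

## Compound list

1 | 2,4,6-trimethoxyphenol | COc1cc(OC)c(O)c(OC)c1 | starting material
2 | 2-fluoro-4,6-dimethoxybenzaldehyde | O=Cc1c(F)cc(OC)cc1OC | starting material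
3 | 2,4-dimethoxy-6-(2,4,6-trimethoxyphenoxy)benzaldehyde (D–E aldehyde) | O=Cc1c(OC)cc(OC)cc1Oc1c(OC)cc(OC)cc1OC | intermediate
4 | 2,4-dimethoxy-6-(2,4,6-trimethoxyphenoxy)phenyl formate | O=COc1c(OC)cc(OC)cc1Oc1c(OC)cc(OC)cc1OC | intermediate (not isolated)
5 | 2,4-dimethoxy-6-(2,4,6-trimethoxyphenoxy)phenol (D–E phenol) | Oc1c(OC)cc(OC)cc1Oc1c(OC)cc(OC)cc1OC | intermediate
6 | 4-bromo-2,6-dimethoxyphenol | COc1cc(Br)cc(OC)c1O | starting material
7 | 2-(4-bromo-2,6-dimethoxyphenoxy)-4,6-dimethoxybenzaldehyde (B–C bromo aldehyde) | O=Cc1c(OC)cc(OC)cc1Oc1c(OC)cc(Br)cc1OC | intermediate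
8 | 2-{4-[2,4-dimethoxy-6-(2,4,6-trimethoxyphenoxy)phenoxy]-2,6-dimethoxyphenoxy}-4,6-dimethoxybenzaldehyde (tetramer aldehyde) | O=Cc1c(OC)cc(OC)cc1Oc1c(OC)cc(Oc2c(OC)cc(OC)cc2Oc2c(OC)cc(OC)cc2OC)cc1OC | intermediate
9 | 2-{4-[2,4-dimethoxy-6-(2,4,6-trimethoxyphenoxy)phenoxy]-2,6-dimethoxyphenoxy}-4,6-dimethoxyphenyl formate (tetramer formate) | O=COc1c(OC)cc(OC)cc1Oc1c(OC)cc(Oc2c(OC)cc(OC)cc2Oc2c(OC)cc(OC)cc2OC)cc1OC | intermediate (not isolated)
10 | 2-{4-[2,4-dimethoxy-6-(2,4,6-trimethoxyphenoxy)phenoxy]-2,6-dimethoxyphenoxy}-4,6-dimethoxyphenol (B–C–D–E tetramer phenol, ArOH) | Oc1c(OC)cc(OC)cc1Oc1c(OC)cc(Oc2c(OC)cc(OC)cc2Oc2c(OC)cc(OC)cc2OC)cc1OC | intermediate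
11 | trichloroethylene | ClC=C(Cl)Cl | starting material
12 | dichloroacetylene | ClC#CCl | intermediate (not isolated)
13 | (E)-1,2-dichlorovinyl ether of 10, ArO–C(Cl)=CHCl | Cl/C=C(/Cl)Oc1c(OC)cc(OC)cc1Oc1c(OC)cc(Oc2c(OC)cc(OC)cc2Oc2c(OC)cc(OC)cc2OC)cc1OC | intermediate
14 | chloroethynyl ether of 10, ArO–C≡C–Cl | ClC#COc1c(OC)cc(OC)cc1Oc1c(OC)cc(Oc2c(OC)cc(OC)cc2Oc2c(OC)cc(OC)cc2OC)cc1OC | intermediate (not isolated)
15 | lithium (aryloxy)acetylide, ArO–C≡C–Li | [Li]C#COc1c(OC)cc(OC)cc1Oc1c(OC)cc(Oc2c(OC)cc(OC)cc2Oc2c(OC)cc(OC)cc2OC)cc1OC | intermediate (not isolated)
16 | ethynyl ether of 10, ArO–C≡CH | C#COc1c(OC)cc(OC)cc1Oc1c(OC)cc(Oc2c(OC)cc(OC)cc2Oc2c(OC)cc(OC)cc2OC)cc1OC | intermediate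
17 | ethoxyacetylene | CCOC#C | starting material
18 | acetone (propan-2-one) | CC(C)=O | starting material
19 | ketene | C=C=O | intermediate (not isolated)
20 | 3-ethoxycyclobut-2-en-1-one | CCOC1=CC(=O)C1 | intermediate
21 | 3-ethoxybuta-1,3-dien-1-one, the (1-ethoxyvinyl)ketene | CCOC(=C)C=C=O | intermediate (not isolated)
22 | 3-(aryloxy)-4-(1-ethoxyethenyl)cyclobut-2-en-1-one, aryl = Ar, racemic | O=C1C=C(Oc2c(OC)cc(OC)cc2Oc2c(OC)cc(Oc3c(OC)cc(OC)cc3Oc3c(OC)cc(OC)cc3OC)cc2OC)C1C(OCC)=C | intermediate (not isolated)
23 | (3E)-3-(aryloxy)-5-ethoxyhexa-1,3,5-trien-1-one, aryl = Ar | O=C=C/C(Oc1c(OC)cc(OC)cc1Oc1c(OC)cc(Oc2c(OC)cc(OC)cc2Oc2c(OC)cc(OC)cc2OC)cc1OC)=C\C(OCC)=C | intermediate (not isolated)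
24 | 3-(aryloxy)-5-ethoxycyclohexa-2,4-dien-1-one, aryl = Ar | O=C1C=C(Oc2c(OC)cc(OC)cc2Oc2c(OC)cc(Oc3c(OC)cc(OC)cc3Oc3c(OC)cc(OC)cc3OC)cc2OC)C=C(OCC)C1 | intermediate (not isolated)
25 | 3-ethoxy-5-(aryloxy)phenol, aryl = Ar (pentamer with ring A as ethoxy phenol) | CCOc1cc(O)cc(Oc2c(OC)cc(OC)cc2Oc2c(OC)cc(Oc3c(OC)cc(OC)cc3Oc3c(OC)cc(OC)cc3OC)cc2OC)c1 | intermediate
26 | target pentamer (CNP0018313.0) | Oc1cc(O)cc(Oc2c(O)cc(O)cc2Oc2c(O)cc(Oc3c(O)cc(O)cc3Oc3c(O)cc(O)cc3O)cc2O)c1 | target

## Step count and risk

Total: 10 steps. Longest linear sequence: 8 steps (steps 1, 2, 4, 5, 6, 7, 9, 10); steps 3 and 8 are one-step branches.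

**Step 9 (key step).** The most likely failure is loss of the aryl ynol ether by oligomerisation at 80–110 °C before the vinylketene intercepts it. The aryloxy group makes the alkyne a weaker ketene acceptor than an alkoxyalkyne, and 20, a vinylogous ester, opens slowly; self-condensation of the vinylketene competes as well. Fallback: set out from 10 and couple it with 1-bromo-3,5-dimethoxybenzene under the copper conditions of step 4 (CuI, picolinic acid, K3PO4, DMSO) to give the pentamer undecamethyl ether F1. Cleavage of its eleven methyl ethers with BBr3 comes back to the route at 26.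

**Step 7.** The terminal aryl ynol ether may be lost by oligomerisation or hydration during work-up, and excess base may lithiate a methoxy-flanked ring position. Fallback: set out from 13, generate 15 as before and quench it with Me3SiCl instead of methanol to give the storable (trimethylsilyl)ethynyl ether F2. Benzannulation of F2 with 20 as in step 9 should give the 2-(trimethylsilyl) phenol F3, silylated between the hydroxyl and the aryloxy group. Protodesilylation of this very electron-rich aryl silane with CF3CO2H in CH2Cl2 comes back to the route at 25.

**Step 4.** Oxidative addition into the electron-rich bromide may be slow with the hindered phenoxide, so that protodebromination of 7 and oxidative degradation of the phenoxide of 5 take over. Fallback: set out from 5 and react it with 4-fluoro-2,6-dimethoxybenzaldehyde (Cs2CO3, DMSO; SNAr para to the formyl group) to give the C–D–E trimer aldehyde F4. Peracid oxidation gives the trimer formate F5, and methanolysis gives the C–D–E trimer phenol F6. SNAr of F6 on 2 comes back to the route at 8 without using 7.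

**Step 1.** The substitution may be slow because the carbonyl of a trioxygenated benzaldehyde is a weak acceptor, and at higher temperature O-demethylation by the phenoxide may set in. Fallback: set out from 1 and couple it with commercial 2-bromo-4,6-dimethoxybenzaldehyde under copper catalysis (CuI, picolinic acid, K3PO4, DMSO), where the ortho formyl group assists the coupling; this comes back to the route at 3 and makes no compound outside the list (F0). If step 3 shows the same sluggishness, the linear sequence given under step 4 bypasses 7.

**Step 10.** Cleavage of eleven ethers may stop short and give mixtures of partly alkylated phenols, and the free polyphenol may be lost by air oxidation during isolation. Fallback: set out from 25, treat with BBr3 as before and acetylate the crude product (Ac2O, pyridine) to give the undecaacetate F7, which is stable and can be separated on silica from incompletely dealkylated material. Deacetylation (NaOMe cat., degassed MeOH, then acidic resin) comes back to the route at 26.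

## Further compounds

F1 | step 9 | pentamer undecamethyl ether, ArO–C6H3(OMe)2-3,5 | COc1cc(OC)cc(Oc2c(OC)cc(OC)cc2Oc2c(OC)cc(Oc3c(OC)cc(OC)cc3Oc3c(OC)cc(OC)cc3OC)cc2OC)c1
F2 | step 7 | (trimethylsilyl)ethynyl ether of 10, ArO–C≡C–SiMe3 | C[Si](C)(C)C#COc1c(OC)cc(OC)cc1Oc1c(OC)cc(Oc2c(OC)cc(OC)cc2Oc2c(OC)cc(OC)cc2OC)cc1OC
F3 | step 7 | 3-(aryloxy)-5-ethoxy-2-(trimethylsilyl)phenol, aryl = Ar | CCOc1cc(O)c([Si](C)(C)C)c(Oc2c(OC)cc(OC)cc2Oc2c(OC)cc(Oc3c(OC)cc(OC)cc3Oc3c(OC)cc(OC)cc3OC)cc2OC)c1
F4 | step 4 | 4-[2,4-dimethoxy-6-(2,4,6-trimethoxyphenoxy)phenoxy]-2,6-dimethoxybenzaldehyde (C–D–E trimer aldehyde) | O=Cc1c(OC)cc(Oc2c(OC)cc(OC)cc2Oc2c(OC)cc(OC)cc2OC)cc1OC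
F5 | step 4 | 4-[2,4-dimethoxy-6-(2,4,6-trimethoxyphenoxy)phenoxy]-2,6-dimethoxyphenyl formate (C–D–E trimer formate) | O=COc1c(OC)cc(Oc2c(OC)cc(OC)cc2Oc2c(OC)cc(OC)cc2OC)cc1OC
F6 | step 4 | 4-[2,4-dimethoxy-6-(2,4,6-trimethoxyphenoxy)phenoxy]-2,6-dimethoxyphenol (C–D–E trimer phenol) | Oc1c(OC)cc(Oc2c(OC)cc(OC)cc2Oc2c(OC)cc(OC)cc2OC)cc1OC
F0 | step 1 | none | none
F7 | step 10 | undecaacetate of the target pentamer | CC(=O)Oc1cc(OC(C)=O)cc(Oc2c(OC(C)=O)cc(OC(C)=O)cc2Oc2c(OC(C)=O)cc(Oc3c(OC(C)=O)cc(OC(C)=O)cc3Oc3c(OC(C)=O)cc(OC(C)=O)cc3OC(C)=O)cc2OC(C)=O)c1
A1 | alternative 1 | pentamer undecamethyl ether | COc1cc(OC)cc(Oc2c(OC)cc(OC)cc2Oc2c(OC)cc(Oc3c(OC)cc(OC)cc3Oc3c(OC)cc(OC)cc3OC)cc2OC)c1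
A2 | alternative 1 | (η5-cyclopentadienyl)(η6-2,5-dichloro-1,3-dimethoxybenzene)ruthenium(1+) hexafluorophosphate | COc1cc(Cl)cc(OC)c1Cl.[cH-]1cccc1.[Ru+2].F[P-](F)(F)(F)(F)F
A3 | alternative 1 | 2-(3,5-dimethoxyphenoxy)-3,5-dimethoxyphenol (A–B phenol) | Oc1cc(OC)cc(OC)c1Oc1cc(OC)cc(OC)c1
A4 | alternative 2 | 2-methoxy-6-(2,4,6-trimethoxyphenoxy)benzene-1,4-diol (D–E hydroquinone) | COc1cc(O)cc(Oc2c(OC)cc(OC)cc2OC)c1O
A5 | alternative 2 | 4-hydroxy-4-(1-methoxyethenyl)-3-(2,4,6-trimethoxyphenoxy)cyclobut-2-en-1-one, racemic | O=C1C=C(Oc2c(OC)cc(OC)cc2OC)C1(O)C(OC)=C
A6 | alternative 3 | pentamer nonamethyl ether with free ring C C2 and C6 hydroxyls | COc1cc(OC)cc(Oc2c(OC)cc(OC)cc2Oc2c(O)cc(Oc3c(OC)cc(OC)cc3Oc3c(OC)cc(OC)cc3OC)cc2O)c1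
A7 | alternative 3 | methyl (2E)-3-[2,4-dimethoxy-6-(2,4,6-trimethoxyphenoxy)phenoxy]-6-[2-(3,5-dimethoxyphenoxy)-3,5-dimethoxyphenoxy]-5-oxohex-2-enoate | COC(=O)/C=C(/Oc1c(OC)cc(OC)cc1Oc1c(OC)cc(OC)cc1OC)CC(=O)COc1cc(OC)cc(OC)c1Oc1cc(OC)cc(OC)c1
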